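Count the lifetimes of E in the east flask before anything else.

all flasks: J 0.00640 M

| charge | Q | E | G | time |
|---|---|---|---|---|
| north-west | 0.0800 M | 0.0960 M |  |  |
| south-west | 0.0320 M | 0.0480 M |  |  |
| north | 0.0800 M | 0.0960 M | 0.0240 M |  |
| east | 0.240 M | 0.0320 M |  | 84 min |

- G in the east run at 84 min, as a share of the Q charged

- Overall: Q + E -> G, with J as catalyst.
- Constant volume, constant temperature.
- Readings of a species count what is bound in complexes too.
- "The second partner" is E.

| run | time / min | [G] / M |
|---|---|---|
| north-west run | 10 | 0.02151 |
| north-west run | 21 | 0.03415 |
| north-west run | 32 | 0.04158 |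
| north-west run | 42 | 0.04587 |
| north-west run | 52 | 0.04897 |
| north-west run | 63 | 0.05106 |
| north-west run | 74 | 0.05230 |
| north-west run | 84 | 0.05329 |
| south-west run | 10 | 0.00605 |
| south-west run | 21 | 0.01044 |
| south-west run | 32 | 0.01428 |
| south-west run | 42 | 0.01593 |
| south-west run | 52 | 0.01767 |
| south-west run | 63 | 0.01869 |
| south-west run | 74 | 0.02009 |
| south-west run | 84 | 0.02102 |
| north run | 10 | 0.04429 |
| north run | 21 | 0.05683 |
| north run | 32 | 0.06338 |
| north run | 42 | 0.06747 |
| north run | 52 | 0.06970 |
| north run | 63 | 0.07157 |
| north run | 74 | 0.07229 |
| north run | 84 | 0.07317 |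

(readings scatter by 2 × 10⁻⁴ M)

I read these tables as fractions of the charge. While Q and E turn one for one, a closed form holds for a second-order rate. The ln of (fraction of E left over fraction of Q left), divided by the difference of the charges and by the time, gives a constant k.

At the first reading of the south-west run, k came to 0.468 M⁻¹ min⁻¹. Over the whole north-west run it came to 0.214 M⁻¹ min⁻¹. Over the whole north run, counting the G made, it came to 0.175 M⁻¹ min⁻¹, the lowest of these. So k did not hold steady across these readings, and I took the lowest value as my low case.

The east flask charges more Q than E, so E is the limiting reagent, and G can reach 13.3% of the Q charged. I treated E as pseudo-first-order and held Q at its charge, which is an approximation. The lifetime count N, the time divided by the lifetime of E, is k times the Q charged times the time.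

With the low constant, N was 3.54; with the early south-west constant it was 9.43. The fraction of E turned is one minus exp(−N), so even the low constant turned nearly all of it in this reckoning. My reckoning gave 12.9% of the Q charged.

The forecast said 11%, lower than my figure, and noted “Mild saturation also lowers it”.

The flask gave 13.1% of the Q charged.

    J + E ⇌ JE, settled at all times (7.630 M⁻¹)
    JE + Q → G + J (13.80 M⁻¹ min⁻¹)
    2 Q → Qe (0.06900 M⁻¹ min⁻¹)
    G + E → L (0.04434 M⁻¹ min⁻¹)

Removing the pairing of Q to Qe changes this result very little. Against the ceiling, the result means that G at 84 min came to 98.5% of the E charged. Put through the same closed form, that is a count of 3.98 lifetimes, above the low-case count of 3.54.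

The earlier runs and the new flask stem from a simulated flask on assumed constants, noise included.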